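The benzene ring is disconnected across C1–C6 and C4–C5 and grown on the chiral chain. Its oxygens at C3 (OMe) and C5 (OH) sit 1,3 to each other and meta to the C1 side chain, the pattern of a 5-substituted cyclohexane-1,3-dione. In one operation dimethyl malonate adds to the β-carbon of an (E)-enone and the adduct closes by Claisen condensation to the six-membered carbocycle. The enone is a methyl ketone whose δ-carbon is the silyl-protected C2' carbinol of (R)-3-hydroxytetradecanoic acid. Decarboxylation with desilylation, monomethylation, dehydrogenation, para-oxidation (C2 oxygen), acetylation and quinone reduction finish the target.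

Key step: step 5

Remark on the chemistry: the target ring is numbered C1 (side chain), C2 (OH), C3 (OMe), C4, C5 (OH), C6, and the side chain C1', C2'. Ring stereocentres of intermediates are carried as epimer mixtures because aromatisation removes them.

Step 1
Reactants: 1 (R)-3-hydroxytetradecanoic acid
Product: 2 (R)-3-hydroxy-N-methoxy-N-methyltetradecanamide
Conditions: MeNH(OMe)·HCl, EDC·HCl, HOBt, N-methylmorpholine, CH2Cl2, 0 °C → rt
Reagents that add atoms: N,O-dimethylhydroxylamine hydrochloride, CNOC.Cl
Why: Carbodiimide/HOBt amide coupling acylates the amine much faster than the free secondary hydroxyl, and the carbinol carbon is not α to the carbonyl, so its (R) configuration is untouched.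

Step 2
Reactants: 2 (R)-3-hydroxy-N-methoxy-N-methyltetradecanamide
Product: 3 (R)-3-(tert-butyldimethylsilyloxy)-N-methoxy-N-methyltetradecanamide
Conditions: TBSCl, imidazole, DMF, rt
Reagents that add atoms: tert-butyldimethylsilyl chloride, CC(C)(C)[Si](C)(C)Cl
Why: Imidazole-promoted silylation of a secondary alcohol should give the silyl ether that carries the carbinol through hydride, ylide and methoxide.

Step 3
Reactants: 3 (R)-3-(tert-butyldimethylsilyloxy)-N-methoxy-N-methyltetradecanamide
Product: 4 (R)-3-(tert-butyldimethylsilyloxy)tetradecanal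
Conditions: iBu2AlH, THF, −78 °C; KNaC4H4O6 (aq)
Reagents that add atoms: none
Why: Weinreb amide reduction stops at the aldehyde because the chelated tetrahedral aluminium adduct survives until aqueous work-up, and the cold non-basic medium avoids β-elimination of the silyloxy group.

Step 4
Reactants: 4 (R)-3-(tert-butyldimethylsilyloxy)tetradecanal; 5 acetonylidenetriphenylphosphorane
Product: 6 (R,E)-6-(tert-butyldimethylsilyloxy)heptadec-3-en-2-one
Conditions: CH2Cl2, 40 °C
Reagents that add atoms: none
Why: Wittig olefination with a ketone-stabilised ylide is E-selective and neutral enough that the β-silyloxy aldehyde should neither eliminate nor lose configuration.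

Step 5
Reactants: 6 (R,E)-6-(tert-butyldimethylsilyloxy)heptadec-3-en-2-one; 7 dimethyl malonate
Product: 9 methyl 6-[(2R)-2-(tert-butyldimethylsilyloxy)tridecyl]-2,4-dioxocyclohexane-1-carboxylate (mixture of ring epimers), via Michael adduct 8 (not isolated)
Conditions: NaOMe (1.2 equiv), 7 (1.3 equiv), MeOH, 0 °C → rt, then 65 °C; HCl (aq), 0 °C, pH 3
Reagents that add atoms: none
Why: Preformed sodium dimethyl malonate adds 1,4 to enone 6 at the β-carbon (future ring C1; bond C1–C6) to give adduct 8, methoxide then enolises the terminal CH3 of the ketone, and that enolate acylates on one malonate ester (bond C4–C5) with loss of methoxide, the sequence being driven by formation of the stabilised sodium β-diketone enolate of 9. The closest known reaction type is the Michael addition–Claisen (Dieckmann-type) annulation of malonates with alk-3-en-2-ones that gives 5-alkylcyclohexane-1,3-diones. The single ring closes by 6-exo-trig attack of the enolate carbon on the ester carbonyl. The two new ring stereocentres (C1 and C6 of 9) are under no control and need none, because decarboxylation and aromatisation erase them, while C2' has no neighbouring carbonyl and keeps its (R) configuration. The step needs 1,4- over 1,2-addition and closure through the methyl group: the soft malonate carbanion secures the first, and the second follows because only the CH3-derived enolate can reach an ester through a six-membered transition state. Loss of the δ-silyloxy group by γ-deprotonation and elimination is held back by letting the weakly basic malonate salt consume the enone at 0 °C to rt before the mixture is heated.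

Step 6
Reactants: 9 methyl 6-[(2R)-2-(tert-butyldimethylsilyloxy)tridecyl]-2,4-dioxocyclohexane-1-carboxylate
Product: 12 5-[(2R)-2-hydroxytridecyl]cyclohexane-1,3-dione, via keto acid 10 (not isolated), via silyl dione 11 (not isolated)
Conditions: NaOH (aq), MeOH, 65 °C; evaporate MeOH; HCl (aq, 2 M), THF, 65 °C
Reagents that add atoms: none
Why: Saponification and acidification give the β-keto acid, which decarboxylates through the usual six-membered cyclic transition state on warming, and the same hot aqueous acid hydrolyses the secondary silyl ether, so the protecting group is shed on purpose without a step of its own.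

Step 7
Reactants: 12 5-[(2R)-2-hydroxytridecyl]cyclohexane-1,3-dione
Product: 13 5-[(2R)-2-hydroxytridecyl]-3-methoxycyclohex-2-en-1-one (both C5 epimers)
Conditions: Me3SiCHN2, MeOH/toluene, 0 °C → rt
Reagents that add atoms: trimethylsilyldiazomethane, C[Si](C)(C)C=[N+]=[N-]
Why: The cyclic 1,3-dione is a vinylogous carboxylic acid that protonates the diazoalkane and is O-methylated, whereas the neutral secondary alcohol is not acidic enough to react, and the two possible enol ethers converge on aromatisation.

Step 8
Reactants: 13 5-[(2R)-2-hydroxytridecyl]-3-methoxycyclohex-2-en-1-one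
Product: 17 3-[(2R)-2-hydroxytridecyl]-5-methoxyphenol, via bis-silyl dienol ether 14 (not isolated), via dienone 15 (not isolated), via silyl ether 16 (not isolated)
Conditions: LiN(iPr)2 (2.3 equiv), THF, −78 °C; Me3SiCl, −78 → 0 °C; Pd(OAc)2 (1.1 equiv), MeCN, rt; HCl (aq), THF, rt
Reagents that add atoms: none
Why: Saegusa–Ito dehydrogenation, in which the base forms the alkoxide and then removes the kinetic α'-proton (ring C6) of the vinylogous ester, both oxygens are silylated to 14, Pd(OAc)2 converts the silyl dienol ether by way of an oxa-π-allyl palladium species and syn β-hydride elimination from C5 into dienone 15, this keto tautomer of a phenol enolises to arene 16, and dilute acid removes the labile trimethylsilyl ether.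

Step 9
Reactants: 17 3-[(2R)-2-hydroxytridecyl]-5-methoxyphenol
Product: 18 2-[(2R)-2-hydroxytridecyl]-6-methoxycyclohexa-2,5-diene-1,4-dione
Conditions: (KSO3)2NO (Fremy's salt, 2.5 equiv), KH2PO4 (aq), acetone, rt
Reagents that add atoms: potassium nitrosodisulfonate, [K+].[K+].[O-]S(=O)(=O)N([O])S(=O)(=O)[O-]
Why: Teuber oxidation, in which one equivalent of the nitroxyl abstracts the phenolic hydrogen and a second delivers oxygen to the free para carbon between OMe and the side chain, the usual course for phenols with an open para position and for 3-methoxy-5-alkylphenols, while the aliphatic secondary alcohol is inert to this oxidant.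

Step 10
Reactants: 18 2-[(2R)-2-hydroxytridecyl]-6-methoxycyclohexa-2,5-diene-1,4-dione
Product: 19 (2R)-1-(5-methoxy-3,6-dioxocyclohexa-1,4-dien-1-yl)tridecan-2-yl acetate
Conditions: Ac2O, pyridine, CH2Cl2, 0 °C → rt
Reagents that add atoms: acetic anhydride, CC(=O)OC(C)=O
Why: Pyridine-mediated O-acetylation of the only hydroxyl in the molecule proceeds with retention at C2', and the quinone should tolerate the weakly nucleophilic medium at low temperature.

Step 11
Reactants: 19 (2R)-1-(5-methoxy-3,6-dioxocyclohexa-1,4-dien-1-yl)tridecan-2-yl acetate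
Product: 20 (2R)-1-(2,5-dihydroxy-3-methoxyphenyl)tridecan-2-yl acetate
Conditions: Na2S2O4 (aq), EtOAc, rt, argon
Reagents that add atoms: none
Why: Dithionite reduction of a 1,4-benzoquinone to its hydroquinone is fast in a two-phase system near neutral pH, where the secondary acetate should neither hydrolyse nor migrate.

Compound list
1 | (R)-3-hydroxytetradecanoic acid | CCCCCCCCCCC[C@H](CC(=O)O)O | starting material
2 | (R)-3-hydroxy-N-methoxy-N-methyltetradecanamide | CCCCCCCCCCC[C@H](CC(=O)N(C)OC)O | intermediate
3 | (R)-3-(tert-butyldimethylsilyloxy)-N-methoxy-N-methyltetradecanamide | CCCCCCCCCCC[C@H](CC(=O)N(C)OC)O[Si](C)(C)C(C)(C)C | intermediate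
4 | (R)-3-(tert-butyldimethylsilyloxy)tetradecanal | CCCCCCCCCCC[C@H](CC=O)O[Si](C)(C)C(C)(C)C | intermediate
5 | acetonylidenetriphenylphosphorane [1-(triphenylphosphoranylidene)propan-2-one] | CC(=O)C=P(c1ccccc1)(c1ccccc1)c1ccccc1 | starting material
6 | (R,E)-6-(tert-butyldimethylsilyloxy)heptadec-3-en-2-one | CCCCCCCCCCC[C@H](C/C=C/C(C)=O)O[Si](C)(C)C(C)(C)C | intermediate
7 | dimethyl malonate | COC(=O)CC(=O)OC | starting material
8 | dimethyl 2-[(6R)-6-(tert-butyldimethylsilyloxy)-2-oxoheptadecan-4-yl]propanedioate (C4 epimers; not isolated) | CCCCCCCCCCC[C@H](CC(CC(C)=O)C(C(=O)OC)C(=O)OC)O[Si](C)(C)C(C)(C)C | intermediate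
9 | methyl 6-[(2R)-2-(tert-butyldimethylsilyloxy)tridecyl]-2,4-dioxocyclohexane-1-carboxylate (ring epimers) | CCCCCCCCCCC[C@H](CC1CC(=O)CC(=O)C1C(=O)OC)O[Si](C)(C)C(C)(C)C | intermediate
10 | 6-[(2R)-2-(tert-butyldimethylsilyloxy)tridecyl]-2,4-dioxocyclohexane-1-carboxylic acid (not isolated) | CCCCCCCCCCC[C@H](CC1CC(=O)CC(=O)C1C(=O)O)O[Si](C)(C)C(C)(C)C | intermediate
11 | 5-[(2R)-2-(tert-butyldimethylsilyloxy)tridecyl]cyclohexane-1,3-dione (not isolated) | CCCCCCCCCCC[C@H](CC1CC(=O)CC(=O)C1)O[Si](C)(C)C(C)(C)C | intermediate
12 | 5-[(2R)-2-hydroxytridecyl]cyclohexane-1,3-dione | CCCCCCCCCCC[C@H](CC1CC(=O)CC(=O)C1)O | intermediate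
13 | 5-[(2R)-2-hydroxytridecyl]-3-methoxycyclohex-2-en-1-one (both C5 epimers) | CCCCCCCCCCC[C@H](CC1CC(=O)C=C(OC)C1)O | intermediate
14 | trimethyl{[(2R)-1-[5-methoxy-3-(trimethylsilyloxy)cyclohexa-2,4-dien-1-yl]tridecan-2-yl]oxy}silane (ring epimers; not isolated) | CCCCCCCCCCC[C@H](CC1C=C(O[Si](C)(C)C)C=C(OC)C1)O[Si](C)(C)C | intermediate
15 | 3-methoxy-5-[(2R)-2-(trimethylsilyloxy)tridecyl]cyclohexa-2,5-dien-1-one (not isolated) | CCCCCCCCCCC[C@H](CC1=CC(=O)C=C(OC)C1)O[Si](C)(C)C | intermediate
16 | 3-methoxy-5-[(2R)-2-(trimethylsilyloxy)tridecyl]phenol (not isolated) | CCCCCCCCCCC[C@H](Cc1cc(O)cc(OC)c1)O[Si](C)(C)C | intermediate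
17 | 3-[(2R)-2-hydroxytridecyl]-5-methoxyphenol | CCCCCCCCCCC[C@H](Cc1cc(O)cc(OC)c1)O | intermediate
18 | 2-[(2R)-2-hydroxytridecyl]-6-methoxycyclohexa-2,5-diene-1,4-dione | CCCCCCCCCCC[C@H](CC1=CC(=O)C=C(OC)C1=O)O | intermediate
19 | (2R)-1-(5-methoxy-3,6-dioxocyclohexa-1,4-dien-1-yl)tridecan-2-yl acetate | CCCCCCCCCCC[C@H](CC1=CC(=O)C=C(OC)C1=O)OC(C)=O | intermediate
20 | (2R)-1-(2,5-dihydroxy-3-methoxyphenyl)tridecan-2-yl acetate (CNP0331604.1) | CCCCCCCCCCC[C@H](Cc1cc(O)cc(OC)c1O)OC(C)=O | target

Total step count: 11. Longest linear sequence: 11 steps (1 → 20).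

Steps most likely to fail

Step 5. What may go wrong: base-induced loss of the silyloxy group (γ-deprotonation of the enone and expulsion of silanolate) competing with conjugate addition, or a stalled ring closure after the addition. Fallback: the bond pairing is reversed. Setting out from aldehyde 4, Wittig olefination with Ph3P=CHCO2Me in CH2Cl2 at rt should give methyl (R,E)-5-(tert-butyldimethylsilyloxy)hexadec-2-enoate F1, whose γ-hydrogens are far less acidic than those of the enone. Treating F1 with methyl acetoacetate and NaOMe in MeOH should lead to conjugate addition of the acetoacetate methylene and then Dieckmann closure of the acetyl methyl onto the enoate ester. This is the other classical entry to 5-alkylcyclohexane-1,3-diones and should give the same dione ester, so the route is rejoined at 9.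

Step 8. What may go wrong: incomplete or misdirected enolisation in the presence of the lithium alkoxide, or slow β-hydride elimination at palladium so that the silyl dienol ether is merely hydrolysed back to the enone. Fallback: selenoxide elimination in place of the palladium-mediated dehydrosilylation. Setting out from 13, LiN(iPr)2 (2.3 equiv) in THF at −78 °C followed by PhSeBr should give 5-[(2R)-2-hydroxytridecyl]-3-methoxy-6-(phenylselanyl)cyclohex-2-en-1-one F2, with selenium entering trans to the C5 substituent and therefore cis to C5–H. H2O2 and pyridine in CH2Cl2 at 0 °C then oxidise selenium, syn-elimination toward C5–H and tautomerisation follow, and the route is rejoined at phenol 17.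

Step 10. What may go wrong: attack of the amine base on the electron-poor quinone ring (conjugate addition and darkening) outpacing acylation of the secondary alcohol. Fallback: the acetate is installed before the oxidation, so that the quinone only has to be reduced. Setting out from 17, Ac2O, pyridine and a little DMAP should give (2R)-1-(3-acetoxy-5-methoxyphenyl)tridecan-2-yl acetate F3. Pyrrolidine (1.1 equiv, CH2Cl2, 0 °C) should cleave only the aryl acetate by aminolysis to give (2R)-1-(3-hydroxy-5-methoxyphenyl)tridecan-2-yl acetate F4. Oxidation of F4 with (KSO3)2NO under the conditions of step 9 should give the acetoxyquinone, rejoining the route at 19.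

Further compounds
F1 | step 5 | methyl (R,E)-5-(tert-butyldimethylsilyloxy)hexadec-2-enoate | CCCCCCCCCCC[C@H](C/C=C/C(=O)OC)O[Si](C)(C)C(C)(C)C
F2 | step 8 | 5-[(2R)-2-hydroxytridecyl]-3-methoxy-6-(phenylselanyl)cyclohex-2-en-1-one | CCCCCCCCCCC[C@H](CC1CC(OC)=CC(=O)C1[Se]c1ccccc1)O
F3 | step 10 | (2R)-1-(3-acetoxy-5-methoxyphenyl)tridecan-2-yl acetate | CCCCCCCCCCC[C@H](Cc1cc(OC(C)=O)cc(OC)c1)OC(C)=O
F4 | step 10 | (2R)-1-(3-hydroxy-5-methoxyphenyl)tridecan-2-yl acetate | CCCCCCCCCCC[C@H](Cc1cc(O)cc(OC)c1)OC(C)=O
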